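**Retrosynthetic overview**
- Feature: the benzenoid ring has OMe on C6 and C8 flanking the C7 ether oxygen, with C4a para to O7. This is the mirror-symmetric 3,5-dimethoxy-4-oxy pattern of syringaldehyde, whose formyl carbon is coumarin C4, so the pyran-2-one ring (O1, C2, C3, C4, C4a, C8a) can be closed last and only C2(=O)–C3 has to be brought in.
- Key disconnection: O1–C2 and C3=C4, back to a 2-hydroxybenzaldehyde carrying the side chain as its acetonide plus (triphenylphosphoranylidene)ketene (O-acylation, then intramolecular Wittig). The diol is released in the last step.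
- O7–C1′ ether: Williamson coupling of 2,4-dihydroxy-3,5-dimethoxybenzaldehyde (syringaldehyde, bromination at C2, copper hydroxylation) with the side-chain primary tosylate under mono-anion conditions.
- C2′/C3′: Sharpless epoxidation of nerol to the (2S,3R)-epoxide, then Payne rearrangement with hydroxide opening (one inversion at C2′) to the (2R,3R)-triol, primary tosylation and acetonide formation. Hydroxide is used for the Payne opening because a phenoxide dianion would be a poor, unselective nucleophile under those conditions.
- Ring order: benzene ring bought (syringaldehyde); temporary dioxolane in step 6; pyran-2-one ring in step 8.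

Key step: step 8

Assumption: the SMILES is read as the (2′R,3′R)-diol; commercial nerol is taken as the geometrically pure Z-olefin, since any geraniol would be carried into the 3′-epimeric series.

**Route**

Step 1
Reactants: 1 syringaldehyde (4-hydroxy-3,5-dimethoxybenzaldehyde)
Product: 2 2-bromo-4-hydroxy-3,5-dimethoxybenzaldehyde
Conditions: Br2 (1.05 equiv), NaOAc, AcOH, 15–20 °C
Reagents that add atoms: bromine, BrBr
Why: Electrophilic aromatic bromination; C2 and C6 are the only free positions, are equivalent by symmetry and are each ortho to one OMe and para to the other, while NaOAc buffers HBr and one equivalent of Br2 limits dibromination.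

Step 2
Reactants: 2 2-bromo-4-hydroxy-3,5-dimethoxybenzaldehyde
Product: 3 2,4-dihydroxy-3,5-dimethoxybenzaldehyde
Conditions: 8% aq NaOH, Cu powder (cat.), reflux, N2; then aq HCl, 0 °C
Reagents that add atoms: sodium hydroxide, [Na+].[OH-]
Why: Ullmann-type copper-catalysed hydroxylation of an aryl bromide activated by the ortho-formyl group (the reaction type that converts 5-bromovanillin into 5-hydroxyvanillin), with the para-phenoxide protecting the aldehyde from Cannizzaro disproportionation.

Step 3
Reactants: 4 nerol ((2Z)-3,7-dimethylocta-2,6-dien-1-ol)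
Product: 5 (2S,3R)-2,3-epoxynerol
Conditions: Ti(OiPr)4 (10 mol %), L-(+)-DET (12 mol %), t-BuOOH (anhydrous), 4 Å MS, CH2Cl2, −20 °C
Reagents that add atoms: tert-butyl hydroperoxide, CC(C)(C)OO
Why: Sharpless asymmetric epoxidation; the titanium tartrate binds the allylic alcohol so only C2=C3 is oxidised and C6=C7 is left alone, L-(+)-DET delivers oxygen to the face that gives the 2S epoxy alcohol, and the Z geometry fixes C3 as R.

Step 4
Reactants: 5 (2S,3R)-2,3-epoxynerol
Product: 7 (2R,3R)-3,7-dimethyloct-6-ene-1,2,3-triol, via terminal epoxide 6 (not isolated)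
Conditions: 0.5 M aq NaOH, t-BuOH, 75 °C
Reagents that add atoms: water, O
Why: Payne rearrangement, in which the C1 alkoxide opens the epoxide at C2 with inversion (2S to 2R) to give terminal epoxide 6, followed by hydroxide opening at the unhindered C1; the tertiary C3 cannot be attacked under basic conditions and stays R, and a direct SN2 attack of hydroxide at C2 of 5 would lead to the same triol.

Step 5
Reactants: 7 (2R,3R)-3,7-dimethyloct-6-ene-1,2,3-triol
Product: 8 (2R,3R)-2,3-dihydroxy-3,7-dimethyloct-6-en-1-yl 4-methylbenzenesulfonate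
Conditions: TsCl (1.05 equiv), Et3N (1.1 equiv), Bu2SnO (2 mol %), CH2Cl2, 0 °C to rt; neutral work-up
Reagents that add atoms: p-toluenesulfonyl chloride, Cc1ccc(cc1)S(=O)(=O)Cl
Why: Tin-catalysed regioselective sulfonylation of a 1,2-diol through its stannylene acetal, which should place the sulfonate on the primary oxygen only while the secondary and tertiary hydroxyls do not react at this stoichiometry.

Step 6
Reactants: 8 (2R,3R)-2,3-dihydroxy-3,7-dimethyloct-6-en-1-yl 4-methylbenzenesulfonate
Product: 9 [(4R,5R)-2,2,5-trimethyl-5-(4-methylpent-3-en-1-yl)-1,3-dioxolan-4-yl]methyl 4-methylbenzenesulfonate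
Conditions: 2,2-dimethoxypropane, CSA (cat.), acetone, rt; Et3N quench
Reagents that add atoms: 2,2-dimethoxypropane, COC(C)(C)OC
Why: Acid-catalysed transketalisation; the only diol left (secondary and tertiary hydroxyl) closes to the dioxolane without breaking a C–O bond at either stereocentre, and the sulfonate and the trisubstituted olefin tolerate catalytic CSA.

Step 7
Reactants: 3 2,4-dihydroxy-3,5-dimethoxybenzaldehyde (slight excess); 9 [(4R,5R)-2,2,5-trimethyl-5-(4-methylpent-3-en-1-yl)-1,3-dioxolan-4-yl]methyl 4-methylbenzenesulfonate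
Product: 10 2-hydroxy-3,5-dimethoxy-4-{[(4R,5R)-2,2,5-trimethyl-5-(4-methylpent-3-en-1-yl)-1,3-dioxolan-4-yl]methoxy}benzaldehyde
Conditions: K2CO3 (1.1 equiv), NaI (cat.), DMF, 85 °C
Reagents that add atoms: none
Why: Williamson ether synthesis (SN2 at the primary sulfonate); one equivalent of weak base ionises only the 4-OH (para to the formyl group, not hydrogen-bonded), while the 2-OH is held in a hydrogen bond to the aldehyde and shielded by CHO and OMe, and the dioxolane stereocentres are not involved.

Step 8
Reactants: 10 2-hydroxy-3,5-dimethoxy-4-{[(4R,5R)-2,2,5-trimethyl-5-(4-methylpent-3-en-1-yl)-1,3-dioxolan-4-yl]methoxy}benzaldehyde; 11 (triphenylphosphoranylidene)ketene (1.3 equiv)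
Product: 13 acetonide of the target, via ester ylide 12 (not isolated)
Conditions: toluene (dry, about 0.05 M), reflux, N2
Reagents that add atoms: none
Why: The acidic, formyl-chelated phenol of 10 protonates the ylide carbon of 11 and the phenoxide then acylates the ketenyl phosphonium ion, a net O–H addition across the C=C of the cumulated ylide that forms O1–C2 and gives the stabilised aryl ester ylide 12. The ylide carbon of 12 attacks the neighbouring formyl carbon in a 6-exo-trig sense and the oxaphosphetane collapses with loss of triphenylphosphine oxide, forming C3=C4 and closing the six-membered pyran-2-one ring by intramolecular Wittig olefination. The closest known reaction type is the Bestmann synthesis of coumarins from salicylaldehydes and (triphenylphosphoranylidene)ketene. No stereocentre is formed and the ring tether enforces the cis C3=C4 geometry. The step needs chemoselectivity only: the phenol is the sole O–H in 10 because the diol is locked in the dioxolane, and the neutral ylide leaves the ketal, the aryl ethers and the C6′=C7′ olefin alone. Moderate dilution in refluxing toluene should favour ring closure of 12 over intermolecular olefination.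

Step 9
Reactants: 13 acetonide of the target
Product: 14 7-{[(2R,3R)-2,3-dihydroxy-3,7-dimethyloct-6-en-1-yl]oxy}-6,8-dimethoxy-2H-chromen-2-one
Conditions: AcOH–H2O (4:1), 45 °C
Reagents that add atoms: none
Why: Acid-catalysed acetal hydrolysis; dilute acetic acid should cleave the dioxolane without protonating the trisubstituted olefin (which would invite ether formation with the tertiary hydroxyl) or opening the lactone, and no bond to C2′ or C3′ is broken.

**Compound list**
1 | syringaldehyde (4-hydroxy-3,5-dimethoxybenzaldehyde) | COc1cc(C=O)cc(OC)c1O | starting material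
2 | 2-bromo-4-hydroxy-3,5-dimethoxybenzaldehyde | COc1cc(C=O)c(Br)c(OC)c1O | intermediate
3 | 2,4-dihydroxy-3,5-dimethoxybenzaldehyde | COc1cc(C=O)c(O)c(OC)c1O | intermediate
4 | nerol ((2Z)-3,7-dimethylocta-2,6-dien-1-ol) | CC(C)=CCC/C(C)=C\CO | starting material
5 | (2S,3R)-2,3-epoxynerol, [(2S,3R)-3-methyl-3-(4-methylpent-3-en-1-yl)oxiran-2-yl]methanol | CC(C)=CCC[C@@]1(C)O[C@H]1CO | intermediate
6 | (2R)-6-methyl-2-[(2R)-oxiran-2-yl]hept-5-en-2-ol (terminal epoxide, formed in situ) | C1O[C@H]1[C@](C)(O)CCC=C(C)C | intermediate
7 | (2R,3R)-3,7-dimethyloct-6-ene-1,2,3-triol | OC[C@@H](O)[C@](C)(O)CCC=C(C)C | intermediate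
8 | (2R,3R)-2,3-dihydroxy-3,7-dimethyloct-6-en-1-yl 4-methylbenzenesulfonate | Cc1ccc(cc1)S(=O)(=O)OC[C@@H](O)[C@](C)(O)CCC=C(C)C | intermediate
9 | [(4R,5R)-2,2,5-trimethyl-5-(4-methylpent-3-en-1-yl)-1,3-dioxolan-4-yl]methyl 4-methylbenzenesulfonate | Cc1ccc(cc1)S(=O)(=O)OC[C@H]2OC(C)(C)O[C@]2(C)CCC=C(C)C | intermediate
10 | 2-hydroxy-3,5-dimethoxy-4-{[(4R,5R)-2,2,5-trimethyl-5-(4-methylpent-3-en-1-yl)-1,3-dioxolan-4-yl]methoxy}benzaldehyde | COc1cc(C=O)c(O)c(OC)c1OC[C@H]2OC(C)(C)O[C@]2(C)CCC=C(C)C | intermediate
11 | (triphenylphosphoranylidene)ketene | O=C=C=P(c1ccccc1)(c2ccccc2)c3ccccc3 | starting material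
12 | 6-formyl-2,4-dimethoxy-3-{[(4R,5R)-2,2,5-trimethyl-5-(4-methylpent-3-en-1-yl)-1,3-dioxolan-4-yl]methoxy}phenyl (triphenyl-λ5-phosphanylidene)acetate (ester ylide, formed in situ) | COc1cc(C=O)c(OC(=O)C=P(c2ccccc2)(c3ccccc3)c4ccccc4)c(OC)c1OC[C@H]5OC(C)(C)O[C@]5(C)CCC=C(C)C | intermediate
13 | 6,8-dimethoxy-7-{[(4R,5R)-2,2,5-trimethyl-5-(4-methylpent-3-en-1-yl)-1,3-dioxolan-4-yl]methoxy}-2H-chromen-2-one | COc1cc2ccc(=O)oc2c(OC)c1OC[C@H]3OC(C)(C)O[C@]3(C)CCC=C(C)C | intermediate
14 | 7-{[(2R,3R)-2,3-dihydroxy-3,7-dimethyloct-6-en-1-yl]oxy}-6,8-dimethoxy-2H-chromen-2-one | COc1cc2ccc(=O)oc2c(OC)c1OC[C@@H](O)[C@](C)(O)CCC=C(C)C | target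

**Step count**
Total steps: 9. Longest linear sequence: 7 steps (nerol 4 to 14, steps 3–9); the aromatic branch (steps 1–2) joins at step 7.

**Steps most likely to fail**

1. Step 8 (key step). The hindered, hydrogen-bonded phenol may add only slowly to the cumulated ylide, the moisture-sensitive ylide may hydrolyse first, or the ester ylide may olefinate a second molecule and oligomerise. Fallback, starting from 10: O-acylation with bromoacetyl bromide and 2,6-lutidine (CH2Cl2, −10 °C) should give the aryl bromoacetate F1. Triphenylphosphine (toluene, rt) should convert this into the phosphonium bromide F2. Triethylamine then generates the same ester ylide, so the sequence rejoins the route at 12 and closes to 13 by the same intramolecular Wittig olefination.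

2. Step 2. Copper may reduce the C–Br bond back to C–H, and the electron-rich dihydroxy aldehyde may degrade oxidatively in hot alkali. Fallback, starting from 2: copper(I)-catalysed methoxylation (NaOMe, CuBr, DMF–MeOH, 110 °C; the reaction type that makes syringaldehyde from 5-bromovanillin) should give 4-hydroxy-2,3,5-trimethoxybenzaldehyde F3. BCl3 (CH2Cl2, −10 to 0 °C) should then cleave only the methyl ether ortho to the formyl group through the carbonyl-chelated boron complex, returning to the route at 3.

3. Step 7. Displacement at the β-branched sulfonate by the di-ortho-substituted, weakly nucleophilic phenoxide may be slow, and forcing conditions would start to alkylate the 2-OH as well. Fallback, starting from 8: K2CO3 in MeOH at 0 °C closes the terminal epoxide 6, which is isolated in this variant. Phenol 3 then opens it at the unhindered ring CH2 with substoichiometric base (K2CO3 0.2 equiv, DMF, 70 °C) to give the diol ether 4-{[(2R,3R)-2,3-dihydroxy-3,7-dimethyloct-6-en-1-yl]oxy}-2-hydroxy-3,5-dimethoxybenzaldehyde F4. 2,2-Dimethoxypropane with catalytic CSA then forms the dioxolane and the route is rejoined at 10.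

**Further compounds**
F1 | step 8 | 6-formyl-2,4-dimethoxy-3-{[(4R,5R)-2,2,5-trimethyl-5-(4-methylpent-3-en-1-yl)-1,3-dioxolan-4-yl]methoxy}phenyl bromoacetate | COc1cc(C=O)c(OC(=O)CBr)c(OC)c1OC[C@H]2OC(C)(C)O[C@]2(C)CCC=C(C)C
F2 | step 8 | [2-(6-formyl-2,4-dimethoxy-3-{[(4R,5R)-2,2,5-trimethyl-5-(4-methylpent-3-en-1-yl)-1,3-dioxolan-4-yl]methoxy}phenoxy)-2-oxoethyl]triphenylphosphonium bromide | COc1cc(C=O)c(OC(=O)C[P+](c2ccccc2)(c3ccccc3)c4ccccc4)c(OC)c1OC[C@H]5OC(C)(C)O[C@]5(C)CCC=C(C)C.[Br-]
F3 | step 2 | 4-hydroxy-2,3,5-trimethoxybenzaldehyde | COc1cc(C=O)c(OC)c(OC)c1O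
F4 | step 7 | 4-{[(2R,3R)-2,3-dihydroxy-3,7-dimethyloct-6-en-1-yl]oxy}-2-hydroxy-3,5-dimethoxybenzaldehyde | COc1cc(C=O)c(O)c(OC)c1OC[C@@H](O)[C@](C)(O)CCC=C(C)C
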